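The pyranone is traced back to a carbocycle. Deleting O1 from between lactone carbon C2 and ring A carbon C8a leaves a 3-arylindan-1-one whose methoxy groups at C4, C6 and C7 become those at C5, C7 and C8 of the coumarin. One Baeyer–Villiger oxidation therefore both widens the five-membered ketone to the six-membered lactone and delivers the fourth oxygen of ring A to a carbon that substitution chemistry on 1,2,4-trimethoxybenzene does not address. Its precursor is the racemic 4,6,7-trimethoxyindanone carrying ring B as a 3-acetoxy-4-methoxyphenyl group at C3, made by hydroarylation and then intramolecular acylation. Dehydrogenation and acetate removal complete the route.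

Key step: step 4

Remark on the chemistry: the target is achiral, so every intermediate that carries the diarylmethine carbon is handled as a racemate. Atom map: trimethoxybenzene C5 → indanone C3a → coumarin C4a, and trimethoxybenzene C6 → C7a → C8a. The methoxy carbons C1, C2 and C4 of trimethoxybenzene become indanone C7, C6 and C4, then coumarin C8, C7 and C5.

Step 1
Reactants: 1 isoferulic acid
Product: 2 (E)-3-(3-acetoxy-4-methoxyphenyl)prop-2-enoic acid
Conditions: Ac2O (1.5 equiv), pyridine, rt; then H2O
Reagents that add atoms: acetic anhydride, CC(=O)OC(C)=O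
Why: Pyridine-promoted O-acetylation of a phenol (nucleophilic acyl substitution) is routine for hydroxycinnamic acids, and the stir with water returns any carboxyl group that was acylated to the free acid.

Step 2
Reactants: 2 (E)-3-(3-acetoxy-4-methoxyphenyl)prop-2-enoic acid; 3 1,2,4-trimethoxybenzene (1.2 equiv)
Product: 4 rac-3-(3-acetoxy-4-methoxyphenyl)-3-(2,4,5-trimethoxyphenyl)propanoic acid
Conditions: CF3CO2H–CH2Cl2 (1:1), rt
Reagents that add atoms: none
Why: In this Brønsted-acid hydroarylation of a cinnamic acid (Friedel–Crafts conjugate alkylation), protonation of 2 is supported by the methoxy group para to the side chain, the benzylic electrophile is captured by C5 of 3 (para to the C2 methoxy, ortho to the C4 methoxy, hence the most nucleophilic carbon), and the new methine centre forms as a racemate that step 5 erases.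

Step 3
Reactants: 4 rac-3-(3-acetoxy-4-methoxyphenyl)-3-(2,4,5-trimethoxyphenyl)propanoic acid
Product: 6 rac-3-(3-acetoxy-4-methoxyphenyl)-4,6,7-trimethoxyindan-1-one, via acyl trifluoroacetate 5 (not isolated)
Conditions: (CF3CO)2O (3 equiv), CF3CO2H, CH2Cl2, 0 °C to rt
Reagents that add atoms: none
Why: In this intramolecular Friedel–Crafts acylation through a mixed anhydride, the only free ring A carbon next to the side chain is ortho to a methoxy group and closes the five-membered ring, whereas ring B offers only carbons ortho or para to the weakly donating acetoxy group and meta to its methoxy group.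

Step 4
Reactants: 6 rac-3-(3-acetoxy-4-methoxyphenyl)-4,6,7-trimethoxyindan-1-one
Product: 8 rac-4-(3-acetoxy-4-methoxyphenyl)-5,7,8-trimethoxy-3,4-dihydrocoumarin, via Criegee adduct 7 (not isolated)
Conditions: mCPBA (1.5 equiv), CF3CO2H (1 equiv), CH2Cl2, 0 °C to rt, dark
Reagents that add atoms: mCPBA (3-chloroperoxybenzoic acid), O=C(OO)c1cccc(Cl)c1
Why: The acid-activated ketone C1 of 6 takes up the peracid to give adduct 7, whose O–O bond breaks while the C1–C7a bond shifts to the proximal oxygen, so O1–C2 and O1–C8a are made in one event (Baeyer–Villiger oxidation, an established conversion of 1-indanones, 3-aryl examples included, into 3,4-dihydrocoumarins). The lactone ring arises not by cyclisation but by one-atom ring expansion, the five-membered carbocycle becoming the six-membered heterocycle through a concerted 1,2-shift of the bond held antiperiplanar to the O–O bond. No stereocentre is created: C3 of 6 becomes C4 of 8 untouched and racemic, and the transient carbinol centre of 7 disappears. The selectivity needed is aryl over methylene migration, and C7a, with a methoxy group ortho (C7) and another para (C4), carries the developing positive charge far better than the primary C2 methylene. Chemoselectivity against arene oxidation rests on the ketone, which keeps ring A deactivated until the insertion, on the acetate, which tames ring B, and on a small excess of oxidant at low temperature.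

Step 5
Reactants: 8 rac-4-(3-acetoxy-4-methoxyphenyl)-5,7,8-trimethoxy-3,4-dihydrocoumarin
Product: 9 4-(3-acetoxy-4-methoxyphenyl)-5,7,8-trimethoxycoumarin
Conditions: DDQ (2 equiv), 1,4-dioxane, reflux
Reagents that add atoms: none
Why: In this quinone dehydrogenation, known for 4-aryl-3,4-dihydrocoumarins, hydride leaves the doubly benzylic C4–H flanked by two donor-substituted rings, loss of a C3 proton gives the conjugated pyranone and removes the stereocentre, and the acetate keeps the ring B phenol away from the oxidant.

Step 6
Reactants: 9 4-(3-acetoxy-4-methoxyphenyl)-5,7,8-trimethoxycoumarin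
Product: 11 3'-hydroxy-5,7,8,4'-tetramethoxy-4-phenylcoumarin, via potassium phenoxide 10 (not isolated)
Conditions: K2CO3 (1.5 equiv), MeOH, rt; then 1 M HCl
Reagents that add atoms: none
Why: Base-mediated transesterification (Zemplén-type methanolysis) removes the aryl acetate, the most electrophilic ester present, and the acidification protonates the phenoxide and recloses any pyranone that opened reversibly.

Compound list
1 | isoferulic acid, (E)-3-(3-hydroxy-4-methoxyphenyl)prop-2-enoic acid | COc1ccc(/C=C/C(=O)O)cc1O | starting material
2 | (E)-3-(3-acetoxy-4-methoxyphenyl)prop-2-enoic acid | COc1ccc(/C=C/C(=O)O)cc1OC(C)=O | intermediate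
3 | 1,2,4-trimethoxybenzene | COc1ccc(OC)c(OC)c1 | starting material
4 | rac-3-(3-acetoxy-4-methoxyphenyl)-3-(2,4,5-trimethoxyphenyl)propanoic acid | O=C(O)CC(c1ccc(OC)c(OC(C)=O)c1)c1cc(OC)c(OC)cc1OC | intermediate
5 | mixed anhydride of 4 and trifluoroacetic acid (acyl trifluoroacetate, racemic, not isolated) | O=C(CC(c1ccc(OC)c(OC(C)=O)c1)c1cc(OC)c(OC)cc1OC)OC(=O)C(F)(F)F | intermediate
6 | rac-3-(3-acetoxy-4-methoxyphenyl)-4,6,7-trimethoxyindan-1-one | O=C1CC(c2ccc(OC)c(OC(C)=O)c2)c2c(OC)cc(OC)c(OC)c12 | intermediate
7 | Criegee adduct, 3-(3-acetoxy-4-methoxyphenyl)-1-hydroxy-4,6,7-trimethoxyindan-1-yl 3-chloroperoxybenzoate (racemic diastereomer mixture, not isolated) | OC1(OOC(=O)c2cccc(Cl)c2)CC(c2ccc(OC)c(OC(C)=O)c2)c2c(OC)cc(OC)c(OC)c12 | intermediate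
8 | rac-4-(3-acetoxy-4-methoxyphenyl)-5,7,8-trimethoxy-3,4-dihydrocoumarin | O=C1CC(c2ccc(OC)c(OC(C)=O)c2)c2c(OC)cc(OC)c(OC)c2O1 | intermediate
9 | 4-(3-acetoxy-4-methoxyphenyl)-5,7,8-trimethoxycoumarin | CC(=O)Oc1cc(-c2cc(=O)oc3c(OC)c(OC)cc(OC)c23)ccc1OC | intermediate
10 | potassium 2-methoxy-5-(5,7,8-trimethoxy-2-oxo-2H-chromen-4-yl)phenoxide (not isolated) | COc1ccc(-c2cc(=O)oc3c(OC)c(OC)cc(OC)c23)cc1[O-].[K+] | intermediate
11 | 3'-hydroxy-5,7,8,4'-tetramethoxy-4-phenylcoumarin | COc1ccc(-c2cc(=O)oc3c(OC)c(OC)cc(OC)c23)cc1O | target

Total step count: 6. Longest linear sequence: 6 steps (1 → 2 → 4 → 6 → 8 → 9 → 11).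

Steps most likely to fail

Step 4.
- What may go wrong: peracid uptake may be slow, because the carbonyl is deactivated by conjugation with the C7 and C4 methoxy groups. Ring A may also suffer electrophilic hydroxylation or oxidative demethylation once the lactone has formed.
- Fallback: the peracid is replaced by a benzylic hydroperoxide rearrangement one oxidation level lower. It sets out from 6. Luche reduction (NaBH4, CeCl3·7H2O, MeOH–THF, 0 °C) should give the indan-1-ol F1. Urea–H2O2 and TsOH·H2O in CH2Cl2–THF should ionise the strongly stabilised benzylic position and trap it as the benzylic hydroperoxide F2. Under the same acid, F2 should undergo Hock-type migration of the ring A carbon to give the chroman-2-ol F3. Dess–Martin periodinane in CH2Cl2 should oxidise the lactol, and the route is rejoined at 8.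

Step 3.
- What may go wrong: closure may be too slow, because the attacked carbon has one ortho donor and two meta methoxy groups. Intermolecular acylation, acyl exchange at the ring B ester or acid-induced cleavage of the diarylmethine bond could then take over.
- Fallback: the in-flask Brønsted-acid activation is given up for a preformed acyl halide and a Lewis-acid-generated acylium ion. It sets out from 4. Oxalyl chloride and catalytic DMF in CH2Cl2 should give the acid chloride F4, freed of volatiles. F4 is then closed with SnCl4 in dilute CH2Cl2 at −20 °C, and the route is rejoined at 6.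

Step 2.
- What may go wrong: protonation of the enoic acid may be incomplete, because its cation is weakened by the meta acetoxy group. Reversible alkylation, a second alkylation on ring A of the product, or slow loss of the acetate in the acid are also possible.
- Fallback: the cationic arylation is exchanged for an organometallic conjugate addition. It sets out from 2. Boc2O, catalytic DMAP and t-BuOH should give the tert-butyl cinnamate F5. Commercial 2,4,5-trimethoxyphenylboronic acid and [Rh(OH)(cod)]2 in dioxane–H2O at 60 °C (Hayashi–Miyaura-type 1,4-addition, achiral catalyst, racemic product) should give the tert-butyl 3,3-diarylpropanoate F6. CF3CO2H–CH2Cl2 cleaves the tert-butyl ester, and the route is rejoined at 4.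

Further compounds
F1 | step 4 | 3-(3-acetoxy-4-methoxyphenyl)-4,6,7-trimethoxyindan-1-ol (racemic diastereomer mixture) | OC1CC(c2ccc(OC)c(OC(C)=O)c2)c2c(OC)cc(OC)c(OC)c12
F2 | step 4 | 3-(3-acetoxy-4-methoxyphenyl)-4,6,7-trimethoxyindan-1-yl hydroperoxide (racemic diastereomer mixture) | OOC1CC(c2ccc(OC)c(OC(C)=O)c2)c2c(OC)cc(OC)c(OC)c12
F3 | step 4 | 4-(3-acetoxy-4-methoxyphenyl)-5,7,8-trimethoxychroman-2-ol (racemic diastereomer mixture) | OC1CC(c2ccc(OC)c(OC(C)=O)c2)c2c(OC)cc(OC)c(OC)c2O1
F4 | step 3 | rac-3-(3-acetoxy-4-methoxyphenyl)-3-(2,4,5-trimethoxyphenyl)propanoyl chloride | O=C(Cl)CC(c1ccc(OC)c(OC(C)=O)c1)c1cc(OC)c(OC)cc1OC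
F5 | step 2 | tert-butyl (E)-3-(3-acetoxy-4-methoxyphenyl)prop-2-enoate | COc1ccc(/C=C/C(=O)OC(C)(C)C)cc1OC(C)=O
F6 | step 2 | rac-tert-butyl 3-(3-acetoxy-4-methoxyphenyl)-3-(2,4,5-trimethoxyphenyl)propanoate | CC(C)(C)OC(=O)CC(c1ccc(OC)c(OC(C)=O)c1)c1cc(OC)c(OC)cc1OC
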